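Slowness of a solid is a clock of its own, and in this flask I count how many lifetimes of the coupling partner that clock allows.

solid substrate 12 mM; coupling partner 18.0 mM; time 25 h

    dissolved substrate + target → side product (k1 = 14 /M/s)
    solid product ⇌ target, rate k2*(cs2 - [target]) while solid is left; crystals form when [target] > cs2 (cs2 = 2.4 mM, k2 = 0.099 /s)
    2 coupling partner → homo dimer (k3 = 0.027 /M/s)
    coupling partner → decomposed reagent (k4 = 0.0012 /s)
    solid substrate ⇌ dissolved substrate, rate k5*(cs5 - [dissolved substrate]) while solid is left; crystals form when [dissolved substrate] > cs5 (cs5 = 4.3 mM, k5 = 7.8 × 10⁻⁴ /s)
    dissolved substrate + coupling partner → target (k6 = 1.8 /M/s)

- in percentages every species weighs as the solid substrate in it: one side product counts as two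
- for target the solid product is counted in
- a doubled species enters its step squared and goes two at a time
- as a solid, counted per litre of solution: solid substrate, solid product
- at the start none of the solid substrate is in solution
- what has only dissolved of solid substrate counts as not reacted
- the reaction counts as stopped when no species that holds the solid substrate changes by six tenths of a point or more over the second half of the time
- run time (flask): 25 h

* at 25 h, what has stopped the reaction, if anything has (for what has run out or reacted, a solid counts together with what of it has only dissolved) (all of the solid substrate has reacted / it is still moving / forward and back rates have come level / the coupling partner has run out first)
* part of the solid substrate that has turned into other species by 25 h (what has only dissolved does not count)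

Two chemists disagree. The first counts charges: 1.50 equivalents of coupling partner stand against the solid substrate, so the solid substrate should be the limiting reagent and conversion should reach 100%. The second counts time. Dissolving runs at most at the dissolution coefficient times the solubility, which is 12.1 mM/h. The lifetime of the coupling partner against decomposition is 0.231 h, and at that feed the charge needs 0.994 h to enter solution, which is longer than that lifetime.

My own reckoning puts the second view into numbers. I suppose that each dissolved substrate is caught as it arrives, so the feed stays full. Target takes dissolved substrate with constant 14 /M/s, larger than the constant 1.8 /M/s with which the coupling partner takes it, so I let two dissolved substrates go per coupling partner, into one side product. Then c(coupling partner) falls by first-order decomposition, 77.8 mM/h at the start, plus half the feed, 6.05 mM/h. I leave the homo dimer out. Integrating down to zero gives the logarithm of one plus the ratio of those two rates, 2.63 lifetimes. This is the working life, the number of lifetimes until decomposition and the feed together have emptied the coupling partner. Over it, by my count, the feed delivers 61.3% of the charge.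

The forecast also sides with time: the coupling partner has run out first, with conversion 64%, on the ground that the coupling partner goes “much faster than the slowly dissolving substrate can use it”. Its number comes from another reckoning than mine and stands higher.

The simulation gives the coupling partner has run out first, with conversion 47.5%. At 25.0 h this flask holds 0% of its coupling partner, while 16.7% of the solid substrate is still solid and 35.8% stands dissolved. So the charge count loses, the forecast is 16 percentage points high and my count 14 points high. The charge count has its region in the flask with the decomposition struck out, where conversion is 100%.

In this flask the crawl of solid substrate into solution holds conversion at 47.5%, and the run with that crawl taken away reaches 100%. The working life gives the span of the conversion: 95.0% of the conversion stands by 0.602 h, which is 2.61 lifetimes against 2.63 counted. For the neighbour charged with 4.5 mM of coupling partner the working life is 1.44 lifetimes, so by the same count the feed delivers 33.5% of the charge, and that flask gives 26.0%.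

The numbers of this flask are those of an exercise; the rest is arithmetic.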